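**Retrosynthetic overview**
- C12–C13 bond and C13 carbinol: oxidative removal of boron from a seven-membered 1,2-oxaborepane. This ring comes from ring expansion of a six-membered 1,2-oxaborinane (C12–B–O–C8), in which C12 shifts 1,2 from boron to a stereodefined lithiated (S)-but-3-en-2-yl carbamate carbon.
- Rings A and B and the oxaborinane form in one operation: enantioselective bromonium-initiated chair–chair cyclisation of (E,E)-homofarnesylboronic acid, ended by a B–OH oxygen at C8. Ring order is ring A, then ring B, then the boracycle (six-membered, later enlarged to seven, then excised).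
- Boronic acid: chemoselective hydroboration of the vinyl terminus of (3E,7E)-4,8,12-trimethyltrideca-1,3,7,11-tetraene.
- Tetraene: sp3–sp2 Negishi coupling of two halves, each made by zirconium-catalysed carboalumination of a small alkyne.

The enantiomer of the catalyst in step 7 is chosen to deliver bromine to the alkene face that gives 3R.
Labdane numbering (C1–C20) is used for the polyene and all cyclised compounds.

**Step 1**
Reactants: 1 but-3-yn-1-ol; 2 vinyl bromide
Product: 4 (3E)-3-methylhexa-3,5-dien-1-ol, via alkenylalane 3 (not isolated)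
Conditions: Me3Al (3 equiv), Cp2ZrCl2 (25 mol %), CH2Cl2, 0 to 23 °C; then 2, Pd(PPh3)4 (5 mol %), ZnCl2 (20 mol %), THF, 23 °C; H2O quench
Reagents that add atoms: trimethylaluminium, C[Al](C)C
Why: Negishi zirconium-catalysed syn-carboalumination puts methyl on the internal alkyne carbon and aluminium on the terminus (E geometry), and the alkenylalane then undergoes Negishi cross-coupling with vinyl bromide with retention of geometry.

**Step 2**
Reactants: 4 (3E)-3-methylhexa-3,5-dien-1-ol
Product: 5 (3E)-6-iodo-4-methylhexa-1,3-diene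
Conditions: I2, PPh3, imidazole, CH2Cl2, 0 °C
Reagents that add atoms: iodine, II
Why: Appel-type iodination of a primary alcohol proceeds by SN2 on the alkoxyphosphonium salt and leaves the diene untouched.

**Step 3**
Reactants: 6 5-bromo-2-methylpent-2-ene; 7 lithium acetylide–ethylenediamine complex
Product: 8 6-methylhept-5-en-1-yne
Conditions: DMSO, 0 to 23 °C
Reagents that add atoms: none
Why: SN2 alkylation of an acetylide by a primary bromide in a dipolar aprotic solvent is fast enough to outrun elimination.

**Step 4**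
Reactants: 8 6-methylhept-5-en-1-yne
Product: 10 (1E)-1-iodo-2,6-dimethylhepta-1,5-diene, via alkenylalane 9 (not isolated)
Conditions: Me3Al (2 equiv), Cp2ZrCl2 (20 mol %), CH2Cl2, 23 °C; then I2, THF, −30 °C
Reagents that add atoms: trimethylaluminium, C[Al](C)C; iodine, II
Why: Negishi carboalumination adds Me and Al syn to the terminal alkyne only (the trisubstituted alkene is inert), and iodinolysis of the C–Al bond retains the E geometry.

**Step 5**
Reactants: 5 (3E)-6-iodo-4-methylhexa-1,3-diene; 10 (1E)-1-iodo-2,6-dimethylhepta-1,5-diene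
Product: 12 (3E,7E)-4,8,12-trimethyltrideca-1,3,7,11-tetraene, via homoallylic zinc iodide 11 (not isolated)
Conditions: 5, Zn dust, LiCl, THF, 30 °C; then 10, PdCl2(dppf) (3 mol %), THF, 23 °C
Reagents that add atoms: none
Why: zinc inserts only into the primary C–I bond, and the Negishi alkyl–alkenyl coupling forms C6–C5 with full retention of alkene geometry, the wide-bite-angle ligand suppressing β-hydride elimination.

**Step 6**
Reactants: 12 (3E,7E)-4,8,12-trimethyltrideca-1,3,7,11-tetraene
Product: 15 [(3E,7E)-4,8,12-trimethyltrideca-3,7,11-trien-1-yl]boronic acid, via homofarnesylbis(isopinocampheyl)borane 13 (not isolated), via diethyl homofarnesylboronate 14 (not isolated)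
Conditions: (−)-Ipc2BH (1.05 equiv), THF, 0 °C; CH3CHO (excess), 23 °C; H2O
Reagents that add atoms: (−)-diisopinocampheylborane, B([C@@H]1C[C@@H]2C[C@H]([C@H]1C)C2(C)C)[C@@H]1C[C@@H]2C[C@H]([C@H]1C)C2(C)C; water, O
Why: Brown hydroboration with a bulky dialkylborane attacks only the monosubstituted vinyl terminus (the selectivity used in dialkylborane routes to homogeraniol and homofarnesol), and acetaldehyde then expels both pinene ligands to leave the boronic ester, which water hydrolyses.

**Step 7**
Reactants: 15 [(3E,7E)-4,8,12-trimethyltrideca-3,7,11-trien-1-yl]boronic acid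
Product: 16 (3R,5S,8S,9S,10R)-3-bromo-13,14,15,16-tetranorlabdane bridged C12–B(OH)–O–C8 (trans-fused tricyclic 2-hydroxy-1,2-oxaborinane; Br equatorial, trans-decalin, C8 methyl axial)
Conditions: 1,3-dibromo-5,5-dimethylhydantoin (0.55 equiv), 3,3'-bis(2,4,6-triisopropylphenyl)-1,1'-binaphthalene-2,2'-diyl N-[3,5-bis(trifluoromethyl)phenyl]phosphoramidothioate (10 mol %, the enantiomer that gives 3R), toluene–CH2Cl2 1:1, −78 °C
Reagents that add atoms: 1,3-dibromo-5,5-dimethylhydantoin, CC1(C)N(Br)C(=O)N(Br)C1=O
Why: Proposed new method: the P=S sulfur of the chiral Lewis base takes Br+ from the hydantoin and passes it to one face of the most electron-rich, least hindered C3=C4 alkene; the bromiranium is opened anti by C5=C10 and then C9=C8 through an all-chair E,E array (Stork–Eschenmoser control), which fixes C3 (Br equatorial), C5, C10 and C9; the C8 cation is caught on its equatorial face by a B–OH oxygen of the C12 boronic acid, closing a trans-fused six-membered ring and setting C8, with the proton going to the hydantoin anion; adventitious water capture at C8 followed by condensation with boron gives the same product; the closest known reaction types are thiophosphoramide/dibromohydantoin asymmetric bromopolyene cyclisations ended by arenes or phenols and bromonium polyene cyclisations ended by carboxylic acids, and a boronic acid has not been used as the terminator.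

**Step 8**
Reactants: 17 (S)-but-3-en-2-ol
Product: 18 (S)-but-3-en-2-yl N,N-diisopropylcarbamate
Conditions: iPr2NC(O)Cl, Et3N, CH2Cl2, reflux
Reagents that add atoms: N,N-diisopropylcarbamoyl chloride, CC(C)N(C(C)C)C(=O)Cl
Why: O-carbamoylation installs the directing and leaving group without touching the stereocentre.

**Step 9**
Reactants: 16 tricyclic 2-hydroxy-1,2-oxaborinane; 18 (S)-but-3-en-2-yl N,N-diisopropylcarbamate
Product: 23 (3R,5S,8S,9S,10R,13R)-3-bromolabd-14-ene-8,13-diol, via B-methoxy oxaborinane 19 (not isolated), via lithiated carbamate 20 (not isolated), via boronate ate complex 21 (not isolated), via ring-expanded oxaborepane 22 (not isolated)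
Conditions: 16, MeOH, 3 Å MS, then evaporate; separately 18 (1.3 equiv), sBuLi (1.2 equiv), TMEDA, Et2O, −78 °C; add 19, −78 to 23 °C; then H2O2, NaOH, THF, 0 °C
Reagents that add atoms: hydrogen peroxide, OO
Why: Proposed new method: the configurationally stable lithiated carbamate adds to boron with retention; ring carbon C12 then shifts 1,2 from boron to C13 antiperiplanar to the departing carbamate (inversion at C13), enlarging the six-membered oxaborinane to the seven-membered oxaborepane; this forms C12–C13 and sets C13 while boron keeps O8 masked, so no protecting group is needed; C–B oxidation with retention gives 13R and releases the C8 alcohol, and any minor decalin antipode from step 7 becomes a separable diastereomer here; the equatorial neopentyl bromide has no antiperiplanar hydrogen and resists both the stabilised carbanion and the basic peroxide; the closest known reaction types are ring enlargement of B-methoxyboracyclanes by lithium carbenoids and lithiation–borylation of acyclic pinacol boronates with lithiated secondary allylic carbamates, neither shown on a cyclic hemiboronic ester with a stereodefined tertiary carbenoid.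

**Compound list**
1 | but-3-yn-1-ol | C#CCCO | starting material
2 | vinyl bromide | C=CBr | starting material
3 | (E)-alkenylalane from 1, O-aluminated | C[Al](C)/C=C(\C)CCO[Al](C)C | intermediate
4 | (3E)-3-methylhexa-3,5-dien-1-ol | OCC/C(C)=C/C=C | intermediate
5 | (3E)-6-iodo-4-methylhexa-1,3-diene | ICC/C(C)=C/C=C | intermediate
6 | 5-bromo-2-methylpent-2-ene | CC(C)=CCCBr | starting material
7 | lithium acetylide–ethylenediamine complex | [Li]C#C.NCCN | starting material
8 | 6-methylhept-5-en-1-yne | C#CCCC=C(C)C | intermediate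
9 | (E)-(2,6-dimethylhepta-1,5-dienyl)dimethylalane | C[Al](C)/C=C(\C)CCC=C(C)C | intermediate
10 | (1E)-1-iodo-2,6-dimethylhepta-1,5-diene | I/C=C(\C)CCC=C(C)C | intermediate
11 | [(3E)-3-methylhexa-3,5-dienyl]zinc iodide | I[Zn]CC/C(C)=C/C=C | intermediate
12 | (3E,7E)-4,8,12-trimethyltrideca-1,3,7,11-tetraene | C=C/C=C(\C)CC/C=C(\C)CCC=C(C)C | intermediate
13 | (E,E)-homofarnesylbis(isopinocampheyl)borane | CC(C)=CCC/C(C)=C/CC/C(C)=C/CCB([C@@H]1C[C@@H]2C[C@H]([C@H]1C)C2(C)C)[C@@H]1C[C@@H]2C[C@H]([C@H]1C)C2(C)C | intermediate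
14 | diethyl (E,E)-homofarnesylboronate | CCOB(OCC)CC/C=C(\C)CC/C=C(\C)CCC=C(C)C | intermediate
15 | [(3E,7E)-4,8,12-trimethyltrideca-3,7,11-trien-1-yl]boronic acid | OB(O)CC/C=C(\C)CC/C=C(\C)CCC=C(C)C | intermediate
16 | (3R,5S,8S,9S,10R)-3-bromo tricyclic 2-hydroxy-1,2-oxaborinane (B on C12, ring O on C8) | OB1CC[C@H]2[C@]3(C)CC[C@@H](Br)C(C)(C)[C@H]3CC[C@]2(C)O1 | intermediate
17 | (S)-but-3-en-2-ol | C=C[C@H](C)O | starting material
18 | (S)-but-3-en-2-yl N,N-diisopropylcarbamate | C=C[C@H](C)OC(=O)N(C(C)C)C(C)C | intermediate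
19 | B-methoxy derivative of 16 | COB1CC[C@H]2[C@]3(C)CC[C@@H](Br)C(C)(C)[C@H]3CC[C@]2(C)O1 | intermediate
20 | (S)-2-lithiobut-3-en-2-yl N,N-diisopropylcarbamate | C=C[C@]([Li])(C)OC(=O)N(C(C)C)C(C)C | intermediate
21 | lithium boronate ate complex of 19 and 20 (configuration at boron undefined) | [Li+].CO[B-]1([C@](C)(C=C)OC(=O)N(C(C)C)C(C)C)CC[C@H]2[C@]3(C)CC[C@@H](Br)C(C)(C)[C@H]3CC[C@]2(C)O1 | intermediate
22 | (13S)-B-methoxy-1,2-oxaborepane (ring B–C13–C12–C11–C9–C8–O; C13 bears methyl and vinyl) | COB1[C@@](C)(C=C)CC[C@H]2[C@]3(C)CC[C@@H](Br)C(C)(C)[C@H]3CC[C@]2(C)O1 | intermediate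
23 | (3R,5S,8S,9S,10R,13R)-3-bromolabd-14-ene-8,13-diol = (1S,2S,4aS,6R,8aR)-6-bromo-1-[(3R)-3-hydroxy-3-methylpent-4-en-1-yl]-2,5,5,8a-tetramethyldecahydronaphthalen-2-ol | C=C[C@](C)(O)CC[C@H]1[C@]2(C)CC[C@@H](Br)C(C)(C)[C@H]2CC[C@]1(C)O | target

**Step count and risks**

Total step count: 9. Longest linear sequence: 6 steps (1, 2, 5, 6, 7, 9).

**Step 7 (proposed new step).**
- Risks: proton loss from the C8 cation, partial cyclisation, modest enantioselectivity.
- The fallback sets out from 15 and comes back at 23, using known chemistry.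
- 15 is condensed with pinacol to homofarnesyl pinacol boronate F1.
- Addition of 20 gives acyclic boronate ate complex F2, which rearranges on warming to tertiary allylic pinacol boronate F3.
- H2O2/NaOH then gives (3R,6E,10E)-geranyllinalool F4.
- Brominative cyclisation of F4 with 2,4,4,6-tetrabromocyclohexa-2,5-dienone in wet MeNO2, with water as terminator, gives 23 together with decalin-antipodal diastereomer F5. The two are separated by chromatography. The yield is low, but the product is a single enantiomer because C13 is already fixed.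

**Step 9 (proposed new step).**
- Risks: loss of methoxide from the ate complex, oxygen migration, slow complexation.
- The fallback sets out from 16 and comes back at 23, using known chemistry on an acyclic boronate.
- Pinacol opens 16 to hydroxy pinacol boronate F6.
- Et3SiOTf/2,6-lutidine gives triethylsilyl ether boronate F7.
- 20 adds to give protected ate complex F8, which rearranges to protected tertiary allylic boronate F9.
- H2O2/NaOH gives O8-triethylsilyl diol F10, and Bu4NF releases 23.

**Step 6.**
- Risks: hydroboration of a trisubstituted alkene after pinene dissociation, incomplete dealkylation.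
- The fallback sets out from 12 and comes back at 15, forming the C–B bond from an organolithium instead.
- Dicyclohexylborane gives homofarnesyldicyclohexylborane F11, which H2O2/NaOH oxidises to (3E,7E)-homofarnesol F12.
- I2/PPh3/imidazole gives homofarnesyl iodide F13.
- t-BuLi at −78 °C gives homofarnesyllithium F14, and B(OMe)3 gives dimethyl homofarnesylboronate F15.
- Dilute HCl gives 15.

**Further compounds**
F1 | step 7 | homofarnesyl pinacol boronate | CC(C)=CCC/C(C)=C/CC/C(C)=C/CCB1OC(C)(C)C(C)(C)O1
F2 | step 7 | acyclic boronate ate complex | [Li+].CC(C)=CCC/C(C)=C/CC/C(C)=C/CC[B-]1([C@](C)(C=C)OC(=O)N(C(C)C)C(C)C)OC(C)(C)C(C)(C)O1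
F3 | step 7 | tertiary allylic pinacol boronate | C=C[C@](C)(B1OC(C)(C)C(C)(C)O1)CC/C=C(\C)CC/C=C(\C)CCC=C(C)C
F4 | step 7 | (3R,6E,10E)-geranyllinalool | C=C[C@](C)(O)CC/C=C(\C)CC/C=C(\C)CCC=C(C)C
F5 | step 7 | decalin-antipodal diastereomer (3S,5R,8R,9R,10S,13R) | C=C[C@](C)(O)CC[C@@H]1[C@@]2(C)CC[C@H](Br)C(C)(C)[C@@H]2CC[C@@]1(C)O
F6 | step 9 | hydroxy pinacol boronate | CC1(C)OB(CC[C@H]2[C@]3(C)CC[C@@H](Br)C(C)(C)[C@H]3CC[C@]2(C)O)OC1(C)C
F7 | step 9 | triethylsilyl ether boronate | CC1(C)OB(CC[C@H]2[C@]3(C)CC[C@@H](Br)C(C)(C)[C@H]3CC[C@]2(C)O[Si](CC)(CC)CC)OC1(C)C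
F8 | step 9 | protected ate complex | [Li+].CC1(C)O[B-](CC[C@H]2[C@]3(C)CC[C@@H](Br)C(C)(C)[C@H]3CC[C@]2(C)O[Si](CC)(CC)CC)([C@](C)(C=C)OC(=O)N(C(C)C)C(C)C)OC1(C)C
F9 | step 9 | protected tertiary allylic boronate | C=C[C@](C)(B1OC(C)(C)C(C)(C)O1)CC[C@H]1[C@]2(C)CC[C@@H](Br)C(C)(C)[C@H]2CC[C@]1(C)O[Si](CC)(CC)CC
F10 | step 9 | O8-triethylsilyl diol | C=C[C@](C)(O)CC[C@H]1[C@]2(C)CC[C@@H](Br)C(C)(C)[C@H]2CC[C@]1(C)O[Si](CC)(CC)CC
F11 | step 6 | homofarnesyldicyclohexylborane | CC(C)=CCC/C(C)=C/CC/C(C)=C/CCB(C1CCCCC1)C1CCCCC1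
F12 | step 6 | (3E,7E)-homofarnesol | OCC/C=C(\C)CC/C=C(\C)CCC=C(C)C
F13 | step 6 | homofarnesyl iodide | ICC/C=C(\C)CC/C=C(\C)CCC=C(C)C
F14 | step 6 | homofarnesyllithium | [Li]CC/C=C(\C)CC/C=C(\C)CCC=C(C)C
F15 | step 6 | dimethyl homofarnesylboronate | COB(OC)CC/C=C(\C)CC/C=C(\C)CCC=C(C)C
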